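The oxirane is traced back to a tertiary C1 carbinol beside an axial C6 leaving group. In that open form the ring oxygens (O1 and O6 axial and anti, O2 to O5 equatorial and alternating) coincide with D-chiro-inositol, so C7 is the only carbon to add. The plan rests on disconnecting C1–O and C7–O to an exocyclic C1=C7 alkene. One osmylation then sets both oxygens and the quaternary centre C1. It exploits the axial C6–O bond, held in the cis-fused 5,6-dioxolane ring on a cyclohexane chair locked by the trans-fused 2,3-disiloxane ring, which closes one alkene face. The precursor is the 1-methylene cyclitol with 4-O-benzyl, 5,6-O-isopropylidene and 2,3-O-disiloxanediyl protection.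

Key step: step 8

Convention: C1 is the quaternary oxirane carbon, C7 the CH2OBz carbon, C2 and C3 the acetoxy carbons, C4 and C5 the carbinols, and C6 the oxirane CH. The inositol locants coincide with this numbering. With C1 to C6 drawn clockwise, β is above and α below the ring. TIPDS stands for 1,1,3,3-tetraisopropyldisiloxane-1,3-diyl.

Assumption: D-chiro-inositol is taken as a commercial chiral-pool material. The cyclic sulfite of step 13 is carried on as both sulfur epimers, since that centre vanishes in step 14.

Remark on the order of events: O2 and O3 are acetylated while O5 and O6 are still ketal-bound and O4 is benzylated, so O4 and O5 cannot be acylated.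

Step 1
Reactants: 1 D-chiro-inositol
Product: 2 1,2:5,6-di-O-isopropylidene-D-chiro-inositol
Conditions: 2,2-dimethoxypropane (2.5 equiv.), p-TsOH·H2O (cat.), DMF, 50 °C
Reagents that add atoms: 2,2-dimethoxypropane, COC(C)(C)OC
Why: Acid-catalysed transketalisation (acetonide formation) under equilibrating conditions should tie up the two axial/equatorial cis pairs O1/O2 and O5/O6 as dioxolanes, whereas a trans-fused ketal across the diequatorial O3/O4 pair is strained and should not persist with limited reagent, and no stereocentre is touched.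

Step 2
Reactants: 2 1,2:5,6-di-O-isopropylidene-D-chiro-inositol
Product: 3 4-O-benzyl-1,2:5,6-di-O-isopropylidene-D-chiro-inositol
Conditions: BnBr (1.1 equiv.), Ag2O (1.5 equiv.), CH2Cl2, rt, dark
Reagents that add atoms: benzyl bromide, BrCc1ccccc1
Why: Ag2O-mediated Williamson monobenzylation of a symmetric vicinal diol, in which the two hydroxyls are homotopic through the C2 axis so that either gives the same ether (its oxygen is O4 from here on), and loss of silver chelation after the first alkylation should hold back the second.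

Step 3
Reactants: 3 4-O-benzyl-1,2:5,6-di-O-isopropylidene-D-chiro-inositol
Product: 4 4-O-benzyl-D-chiro-inositol
Conditions: TFA/H2O (4:1), rt
Reagents that add atoms: none
Why: Acid-catalysed ketal hydrolysis frees O1, O2, O5 and O6 while the benzyl ether is inert, and because only ketal C–O bonds break all ring stereocentres are kept.

Step 4
Reactants: 4 4-O-benzyl-D-chiro-inositol
Product: 5 4-O-benzyl-2,3-O-TIPDS-D-chiro-inositol
Conditions: TIPDSCl2 (1.05 equiv.), pyridine, −20 °C to rt
Reagents that add atoms: 1,3-dichloro-1,1,3,3-tetraisopropyldisiloxane, CC(C)[Si](Cl)(C(C)C)O[Si](Cl)(C(C)C)C(C)C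
Why: Regioselective cyclic silylation, in which the first Si–O bond should form at an open equatorial hydroxyl (O2 or O3) and the second chlorosilane should close on the neighbouring equatorial oxygen, following the known preference of this reagent in inositols for vicinal trans-diequatorial diols over axial/equatorial cis pairs, while O5 is screened by the benzyl ether and axial O6.

Step 5
Reactants: 5 4-O-benzyl-2,3-O-TIPDS-D-chiro-inositol
Product: 6 4-O-benzyl-5,6-O-isopropylidene-2,3-O-TIPDS-D-chiro-inositol
Conditions: 2,2-dimethoxypropane, PPTS (cat.), acetone, rt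
Reagents that add atoms: 2,2-dimethoxypropane, COC(C)(C)OC
Why: Acid-catalysed acetonide formation can bridge only the one remaining cis pair O5/O6, because O1 and O6 are trans-diaxial, so the axial C1 hydroxyl should be left as the single free alcohol.

Step 6
Reactants: 6 4-O-benzyl-5,6-O-isopropylidene-2,3-O-TIPDS-D-chiro-inositol
Product: 7 4-O-benzyl-5,6-O-isopropylidene-2,3-O-TIPDS-D-chiro-inos-1-ose (C1 ketone)
Conditions: Dess–Martin periodinane, CH2Cl2, rt
Reagents that add atoms: none
Why: Dess–Martin oxidation turns the axial secondary alcohol into the ketone under neutral, non-enolising conditions, so C2 and C6 should not epimerise and no β-oxygen should be eliminated.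

Step 7
Reactants: 7 4-O-benzyl-5,6-O-isopropylidene-2,3-O-TIPDS-D-chiro-inos-1-ose; 8 methyltriphenylphosphonium bromide
Product: 9 4-O-benzyl-1-deoxy-5,6-O-isopropylidene-1-methylidene-2,3-O-TIPDS-D-chiro-inositol
Conditions: 8, KN(SiMe3)2, THF, 0 °C; then 7, −78 °C to rt
Reagents that add atoms: 8 methyltriphenylphosphonium bromide, C[P+](c1ccccc1)(c1ccccc1)c1ccccc1.[Br-]
Why: Wittig methylenation with the non-stabilised ylide at low temperature brings in C7, and β-elimination from the inosose should be held back because both β-oxygens (O3 and O5) are equatorial and ring-bound and thus poorly aligned with an enolate π system.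

Step 8
Reactants: 9 4-O-benzyl-1-deoxy-5,6-O-isopropylidene-1-methylidene-2,3-O-TIPDS-D-chiro-inositol
Product: 11 4-O-benzyl-1-C-(hydroxymethyl)-5,6-O-isopropylidene-2,3-O-TIPDS-D-chiro-inositol, via cyclic osmate ester 10 (not isolated)
Conditions: OsO4 (5 mol %), NMO (2 equiv.), acetone/t-BuOH/H2O, rt
Reagents that add atoms: osmium tetroxide, O=[Os](=O)(=O)=O; N-methylmorpholine N-oxide, C[N+]1([O-])CCOCC1; water, O
Why: Upjohn dihydroxylation, in which OsO4 adds suprafacially to the 1,1-disubstituted C1=C7 alkene by a concerted [3+2] cycloaddition, the hexavalent osmium glycolate 10 is hydrolysed, and NMO returns the metal to the octavalent state. The closest known reaction type is the osmylation of methylenecyclohexanes bearing an axial allylic oxygen substituent, which takes place anti to that substituent. No ring of the product is closed; only the transient five-membered osmate ring forms, through the cycloaddition itself. The one new stereocentre, C1, is under substrate control: the trans-fused disiloxane ring locks the chair, the C6–O bond stands axial on the β face next to the alkene and carries the cis-fused dioxolane, and equatorial O2 lies near the alkene plane and biases neither face, so osmium should approach from the α face and leave O1 axial (α) and C7 equatorial (β). Only facial selectivity is required, since 9 has a single alkene and its benzyl ether, ketal and silyl ethers are inert to the oxidant. O1 then lies antiperiplanar to the C6–O bond, the geometry used in step 15.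

Step 9
Reactants: 11 4-O-benzyl-1-C-(hydroxymethyl)-5,6-O-isopropylidene-2,3-O-TIPDS-D-chiro-inositol; 12 benzoyl chloride
Product: 13 1-C-(benzoyloxymethyl)-4-O-benzyl-5,6-O-isopropylidene-2,3-O-TIPDS-D-chiro-inositol
Conditions: 12 (1.1 equiv.), pyridine, CH2Cl2, 0 °C
Reagents that add atoms: 12 benzoyl chloride, O=C(Cl)c1ccccc1
Why: Selective O-acylation (nucleophilic acyl substitution), since the primary C7 hydroxyl should be benzoylated far faster than the hindered tertiary axial C1 hydroxyl.

Step 10
Reactants: 13 1-C-(benzoyloxymethyl)-4-O-benzyl-5,6-O-isopropylidene-2,3-O-TIPDS-D-chiro-inositol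
Product: 14 1-C-(benzoyloxymethyl)-4-O-benzyl-5,6-O-isopropylidene-D-chiro-inositol
Conditions: Et3N·3HF, THF, rt
Reagents that add atoms: none
Why: Fluoride-mediated desilylation with a slightly acidic HF source cleaves both Si–O bonds of the disiloxane bridge while ketal, benzyl ether and benzoate stay, and the absence of free base should prevent benzoyl migration.

Step 11
Reactants: 14 1-C-(benzoyloxymethyl)-4-O-benzyl-5,6-O-isopropylidene-D-chiro-inositol; 15 acetic anhydride
Product: 16 2,3-di-O-acetyl-1-C-(benzoyloxymethyl)-4-O-benzyl-5,6-O-isopropylidene-D-chiro-inositol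
Conditions: 15, pyridine, rt
Reagents that add atoms: 15 acetic anhydride, CC(=O)OC(C)=O
Why: Pyridine-mediated O-acetylation esterifies the two equatorial secondary hydroxyls O2 and O3, while the tertiary C1 hydroxyl should stay free without an acyl-transfer catalyst and O4, O5 and O6 are masked.

Step 12
Reactants: 16 2,3-di-O-acetyl-1-C-(benzoyloxymethyl)-4-O-benzyl-5,6-O-isopropylidene-D-chiro-inositol
Product: 17 2,3-di-O-acetyl-1-C-(benzoyloxymethyl)-4-O-benzyl-D-chiro-inositol
Conditions: TFA/H2O (9:1), CH2Cl2, 0 °C
Reagents that add atoms: none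
Why: Acid-catalysed ketal hydrolysis unmasks the cis O5/O6 diol, with esters and benzyl ether stable to cold aqueous acid and the tertiary carbinol too electron-poor to ionise.

Step 13
Reactants: 17 2,3-di-O-acetyl-1-C-(benzoyloxymethyl)-4-O-benzyl-D-chiro-inositol
Product: 18 5,6-cyclic sulfite of 17 (both sulfur epimers)
Conditions: SOCl2 (1.2 equiv.), pyridine, CH2Cl2, 0 °C
Reagents that add atoms: thionyl chloride, O=S(Cl)Cl
Why: Cyclic sulfite formation, in which thionyl chloride bridges the cis O5/O6 pair in a five-membered ring that O1 cannot enter because it is trans-diaxial to O6.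

Step 14
Reactants: 18 5,6-cyclic sulfite of 17
Product: 19 5,6-cyclic sulfate of 17
Conditions: RuCl3·xH2O (cat.), NaIO4 (1.5 equiv.), MeCN/CH2Cl2/H2O, 0 °C
Reagents that add atoms: sodium periodate, [Na+].[O-]I(=O)(=O)=O
Why: Sharpless-type oxidation of a cyclic sulfite with catalytic RuO4 made from RuCl3 and NaIO4 should be complete within minutes at 0 °C, conditions that benzyl ethers, esters and tertiary alcohols are known to survive.

Step 15
Reactants: 19 5,6-cyclic sulfate of 17
Product: 21 [(1S,2R,3S,4R,5R,6S)-2,3-diacetoxy-4-benzyloxy-5-hydroxy-7-oxabicyclo[4.1.0]heptan-1-yl]methyl benzoate, via sodium sulfate monoester 20 (not isolated)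
Conditions: NaH (1.1 equiv.), THF, 0 °C; then H2SO4 (cat.), H2O (2 equiv.), THF, rt
Reagents that add atoms: none
Why: Deprotonation of the tertiary C1 hydroxyl gives an alkoxide antiperiplanar to the axial C6–O bond of the cyclic sulfate, so a 3-exo-tet intramolecular SN2 (Williamson-type oxirane closure of a hydroxy cyclic sulfate) should invert C6 to the α-oxirane and leave O5 as its sulfate monoester, which catalytic acid with a minimum of water cleaves at the S–O bond without touching C5.

Step 16
Reactants: 21 [(1S,2R,3S,4R,5R,6S)-2,3-diacetoxy-4-benzyloxy-5-hydroxy-7-oxabicyclo[4.1.0]heptan-1-yl]methyl benzoate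
Product: 22 [(1S,2R,3S,4R,5R,6S)-2,3-diacetoxy-4,5-dihydroxy-7-oxabicyclo[4.1.0]heptan-1-yl]methyl benzoate (CNP0171674.1)
Conditions: H2 (1 atm), Pd/C, EtOAc, rt
Reagents that add atoms: none
Why: Catalytic hydrogenolysis of the benzyl ether in a neutral aprotic solvent frees O4, while the non-benzylic oxirane and the esters are not reduced and the acetates should not migrate in the absence of base.

Compound list
1 | D-chiro-inositol (O1α, O2α, O3β, O4α, O5β, O6β; O1 and O6 axial) | O[C@@H]1[C@H](O)[C@@H](O)[C@H](O)[C@@H](O)[C@H]1O | starting material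
2 | 1,2:5,6-di-O-isopropylidene-D-chiro-inositol | CC1(C)O[C@@H]2[C@H](O1)[C@@H](O)[C@H](O)[C@H]3OC(C)(C)O[C@@H]23 | intermediate
3 | 4-O-benzyl-1,2:5,6-di-O-isopropylidene-D-chiro-inositol | CC1(C)O[C@@H]2[C@H](O1)[C@@H](O)[C@H](OCc1ccccc1)[C@H]3OC(C)(C)O[C@@H]23 | intermediate
4 | 4-O-benzyl-D-chiro-inositol | O[C@@H]1[C@H](O)[C@@H](O)[C@H](OCc2ccccc2)[C@@H](O)[C@H]1O | intermediate
5 | 4-O-benzyl-2,3-O-TIPDS-D-chiro-inositol | O[C@@H]1[C@@H]2O[Si](C(C)C)(C(C)C)O[Si](C(C)C)(C(C)C)O[C@H]2[C@H](OCc2ccccc2)[C@@H](O)[C@H]1O | intermediate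
6 | 4-O-benzyl-5,6-O-isopropylidene-2,3-O-TIPDS-D-chiro-inositol (free axial C1 hydroxyl) | O[C@@H]1[C@@H]2O[Si](C(C)C)(C(C)C)O[Si](C(C)C)(C(C)C)O[C@H]2[C@H](OCc2ccccc2)[C@H]2OC(C)(C)O[C@@H]12 | intermediate
7 | 4-O-benzyl-5,6-O-isopropylidene-2,3-O-TIPDS-D-chiro-inos-1-ose (C1 ketone) | O=C1[C@@H]2O[Si](C(C)C)(C(C)C)O[Si](C(C)C)(C(C)C)O[C@H]2[C@H](OCc2ccccc2)[C@H]2OC(C)(C)O[C@@H]12 | intermediate
8 | methyltriphenylphosphonium bromide | C[P+](c1ccccc1)(c1ccccc1)c1ccccc1.[Br-] | starting material
9 | 4-O-benzyl-1-deoxy-5,6-O-isopropylidene-1-methylidene-2,3-O-TIPDS-D-chiro-inositol | C=C1[C@@H]2O[Si](C(C)C)(C(C)C)O[Si](C(C)C)(C(C)C)O[C@H]2[C@H](OCc2ccccc2)[C@H]2OC(C)(C)O[C@@H]12 | intermediate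
10 | cyclic osmate ester of 11 (hexavalent osmium bridging O1α and O7) | O=[Os]1(=O)OC[C@@]2(O1)[C@@H]3O[Si](C(C)C)(C(C)C)O[Si](C(C)C)(C(C)C)O[C@H]3[C@H](OCc3ccccc3)[C@H]3OC(C)(C)O[C@@H]23 | intermediate
11 | 4-O-benzyl-1-C-(hydroxymethyl)-5,6-O-isopropylidene-2,3-O-TIPDS-D-chiro-inositol (O1α axial, C7β equatorial) | OC[C@@]1(O)[C@@H]2O[Si](C(C)C)(C(C)C)O[Si](C(C)C)(C(C)C)O[C@H]2[C@H](OCc2ccccc2)[C@H]2OC(C)(C)O[C@@H]12 | intermediate
12 | benzoyl chloride | O=C(Cl)c1ccccc1 | starting material
13 | 1-C-(benzoyloxymethyl)-4-O-benzyl-5,6-O-isopropylidene-2,3-O-TIPDS-D-chiro-inositol | O=C(OC[C@@]1(O)[C@@H]2O[Si](C(C)C)(C(C)C)O[Si](C(C)C)(C(C)C)O[C@H]2[C@H](OCc2ccccc2)[C@H]2OC(C)(C)O[C@@H]12)c1ccccc1 | intermediate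
14 | 1-C-(benzoyloxymethyl)-4-O-benzyl-5,6-O-isopropylidene-D-chiro-inositol | O=C(OC[C@@]1(O)[C@H](O)[C@@H](O)[C@H](OCc2ccccc2)[C@H]2OC(C)(C)O[C@@H]12)c1ccccc1 | intermediate
15 | acetic anhydride | CC(=O)OC(C)=O | starting material
16 | 2,3-di-O-acetyl-1-C-(benzoyloxymethyl)-4-O-benzyl-5,6-O-isopropylidene-D-chiro-inositol | O=C(OC[C@@]1(O)[C@H](OC(C)=O)[C@@H](OC(C)=O)[C@H](OCc2ccccc2)[C@H]2OC(C)(C)O[C@@H]12)c1ccccc1 | intermediate
17 | 2,3-di-O-acetyl-1-C-(benzoyloxymethyl)-4-O-benzyl-D-chiro-inositol | O=C(OC[C@@]1(O)[C@H](OC(C)=O)[C@@H](OC(C)=O)[C@H](OCc2ccccc2)[C@@H](O)[C@H]1O)c1ccccc1 | intermediate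
18 | 5,6-cyclic sulfite of 17 (both sulfur epimers) | O=C(OC[C@@]1(O)[C@H](OC(C)=O)[C@@H](OC(C)=O)[C@H](OCc2ccccc2)[C@H]2OS(=O)O[C@@H]12)c1ccccc1 | intermediate
19 | 5,6-cyclic sulfate of 17 | O=C(OC[C@@]1(O)[C@H](OC(C)=O)[C@@H](OC(C)=O)[C@H](OCc2ccccc2)[C@H]2OS(=O)(=O)O[C@@H]12)c1ccccc1 | intermediate
20 | sodium salt of the O5 sulfate monoester of 21 (α-oxirane closed, O5β sulfated) | CC(=O)O[C@H]1[C@H](OCc2ccccc2)[C@@H](OS(=O)(=O)[O-])[C@@H]2O[C@]2(COC(=O)c2ccccc2)[C@@H]1OC(C)=O.[Na+] | intermediate
21 | [(1S,2R,3S,4R,5R,6S)-2,3-diacetoxy-4-benzyloxy-5-hydroxy-7-oxabicyclo[4.1.0]heptan-1-yl]methyl benzoate | CC(=O)O[C@H]1[C@H](OCc2ccccc2)[C@@H](O)[C@@H]2O[C@]2(COC(=O)c2ccccc2)[C@@H]1OC(C)=O | intermediate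
22 | [(1S,2R,3S,4R,5R,6S)-2,3-diacetoxy-4,5-dihydroxy-7-oxabicyclo[4.1.0]heptan-1-yl]methyl benzoate (CNP0171674.1) | CC(=O)O[C@H]1[C@H](O)[C@@H](O)[C@@H]2O[C@]2(COC(=O)c2ccccc2)[C@@H]1OC(C)=O | target

Total step count: 16. Longest linear sequence: 16 steps (1 to 22).

Steps most likely to fail

Step 8. The crowded alkene may react sluggishly, or the facial preference may erode if the chair is distorted by the two fused rings.
- The fallback replaces alkene oxidation by carbonyl addition, so a different element controls C1. It sets out from ketone 7.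
- A Corey–Chaykovsky reaction with dimethylsulfoxonium methylide (Me3S(O)I, NaH, DMSO/THF) forms its betaine reversibly, so the new C1–C7 bond should settle equatorial (β) with O1 axial (α). This should give the spiro-oxirane at C1 F1.
- Benzoic acid with catalytic PhCO2Cs in DMF at 80 °C should then open the oxirane at the unhindered C7 by SN2. The fallback comes back to the route at 13, bypassing 9 and 11.

Step 4. The bridge may be misplaced (first silylation at O5, then closure on axial O6), or the pentaol may be silylated twice.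
- The fallback inverts the order of protection and sets out from 1.
- TIPDSCl2 (1 equiv.) in pyridine/DMF should start at O2, which is equivalent to O5 by symmetry, and close on O3. This should give 2,3-O-TIPDS-D-chiro-inositol F2.
- Acetonide formation can then take only the last cis pair O5/O6, giving 5,6-O-isopropylidene-2,3-O-TIPDS-D-chiro-inositol F3.
- BnBr/Ag2O should alkylate equatorial O4 in preference to the doubly flanked axial O1. The fallback comes back to the route at 6.

Step 15. The C1 alkoxide may pass acyl groups around before it closes the ring, or the oxirane may open under acid while the sulfate monoester is cleaved.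
- The fallback avoids both base and acid and sets out from triol 17.
- It is a Mitsunobu-type cyclodehydration (PPh3, DIAD, toluene/THF, rt). The cis O5/O6 pair is taken up by phosphorus, and only the C6 oxyphosphonium form has an antiperiplanar internal nucleophile (O1).
- The oxirane should therefore close with inversion at C6. The fallback comes back to the route at 21, bypassing 18 to 20.

Further compounds
F1 | step 8 | spiro-oxirane at C1 (O1α axial, C7β equatorial) of the 4-O-benzyl-5,6-O-isopropylidene-2,3-O-TIPDS cyclitol | C1O[C@@]12[C@@H]3O[Si](C(C)C)(C(C)C)O[Si](C(C)C)(C(C)C)O[C@H]3[C@H](OCc3ccccc3)[C@H]3OC(C)(C)O[C@@H]23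
F2 | step 4 | 2,3-O-TIPDS-D-chiro-inositol | O[C@@H]1[C@@H]2O[Si](C(C)C)(C(C)C)O[Si](C(C)C)(C(C)C)O[C@H]2[C@H](O)[C@@H](O)[C@H]1O
F3 | step 4 | 5,6-O-isopropylidene-2,3-O-TIPDS-D-chiro-inositol | O[C@@H]1[C@@H]2O[Si](C(C)C)(C(C)C)O[Si](C(C)C)(C(C)C)O[C@H]2[C@H](O)[C@H]2OC(C)(C)O[C@@H]12
F0 | step 15 | none | none
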